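**Plan**
- Cuts, in retrosynthetic order: the benzylic ester C–O bond between the C6 CH2 and the rhizonic acid carboxyl; the C3–OH bond (back to a lactone CH2); the C3a–C3 and C3–O2 bonds of the lactone, both to one CH2 from dibromomethane; the aryl–CO2H bond (to CO2) and the silyl ether, back to 2,6-dimethoxybenzoic acid.
- Enabling feature (phthalide numbering: C1 carbonyl, O2, C3, C3a, C4–C7, C7a): C3 is one carbon joining ring carbon C3a to lactone oxygen O2, and C3a is the only hydrogen-bearing carbon next to C7a, which holds the carboxyl; the other neighbour, C7, carries oxygen. The carboxylate can therefore steer palladium to C3a, and a one-carbon dihalide closes ring C.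
- Forward order: symmetric arene → benzoic acid 6 → lactone ring C by C–H alkylation–lactonization → C3 hydroxylation → C7 O-demethylation → enzymatic acetylation → desilylation → Mitsunobu union with rhizonic acid (2 steps from its methyl ester precursor) → enzymatic deacetylation.
- Stereochemistry: the single stereocentre, C3 (R), comes from a lipase-catalysed dynamic kinetic acetylation of the racemising hemiacetal. It is carried as the acetate and released last by lipase alcoholysis, which does not break the C3–O bond.

Key step: step 5

Remark 1: a 3-hydroxyphthalide can epimerise through its open 2-formylbenzoic acid form; it is assumed that the (R)-hemiacetal holds its configuration under neutral, aprotic conditions at or below 25 °C, so it is set free only in the last step.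
Remark 2: the lipase is assumed to acetylate the (R)-hemiacetal faster, as the usual size model for lipase acylation of secondary alcohols predicts when C3a counts as the large and O2 as the medium substituent.

**Route**

Step 1
Reactants: 1 2,6-dimethoxybenzoic acid
Product: 2 2,6-dimethoxybenzyl alcohol
Conditions: LiAlH4, THF, 0 °C to reflux; H2O, aq. NaOH work-up
Reagents that add atoms: none
Why: Hydride reduction of a carboxylic acid by LiAlH4 should give the primary benzylic alcohol and leaves the aryl methyl ethers untouched.

Step 2
Reactants: 2 2,6-dimethoxybenzyl alcohol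
Product: 3 [(2,6-dimethoxybenzyl)oxy]triisopropylsilane
Conditions: TIPSCl, imidazole, DMF, 25 °C
Reagents that add atoms: chlorotriisopropylsilane, CC(C)[Si](Cl)(C(C)C)C(C)C
Why: Silylation of a primary alcohol with a silyl chloride and imidazole; the bulky TIPS ether is chosen to withstand n-BuLi, phosphate base at 140 °C and an amide base.

Step 3
Reactants: 3 [(2,6-dimethoxybenzyl)oxy]triisopropylsilane
Product: 4 [(3-bromo-2,6-dimethoxybenzyl)oxy]triisopropylsilane
Conditions: NBS (1.0 equiv), MeCN, 0 °C to 25 °C
Reagents that add atoms: N-bromosuccinimide, O=C1CCC(=O)N1Br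
Why: Electrophilic aromatic bromination goes ortho to one methoxy group and para to the other; the two such positions are equivalent by symmetry and one equivalent of NBS should stop at the monobromide.

Step 4
Reactants: 4 [(3-bromo-2,6-dimethoxybenzyl)oxy]triisopropylsilane
Product: 6 2,4-dimethoxy-3-[(triisopropylsilyloxy)methyl]benzoic acid, via aryllithium 5 (not isolated)
Conditions: n-BuLi, THF, −78 °C; then CO2 (gas), −78 °C to 0 °C; cold dilute HCl to pH 3
Reagents that add atoms: carbon dioxide, O=C=O
Why: Bromine–lithium exchange at −78 °C outruns any deprotonation and the aryllithium is carboxylated by CO2, which places the carboxyl carbon next to one methoxy group and one free C–H.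

Step 5
Reactants: 6 2,4-dimethoxy-3-[(triisopropylsilyloxy)methyl]benzoic acid; 7 dibromomethane
Product: 9 5,7-dimethoxy-6-[(triisopropylsilyloxy)methyl]phthalide, via bromomethyl benzoate salt 8 (not isolated)
Conditions: Pd(OAc)2 (10 mol %), K2HPO4 (3 equiv), CH2Br2 as solvent, 140 °C, sealed vessel
Reagents that add atoms: none
Why: The potassium carboxylate of 6 binds divalent palladium and directs concerted metalation–deprotonation of the only free ortho C–H (the future C3a) to a five-membered palladacycle; oxidative addition of dibromomethane to tetravalent palladium and C–C reductive elimination then form the aryl–CH2Br bond of 8. The carboxylate displaces bromide in a 5-exo-tet SN2 closure that makes the C3–O2 bond and ring C. The closest known reaction is the Pd(OAc)2-catalysed ortho C–H alkylation–lactonization of benzoic acids with dihaloalkanes, used here without change. No stereocentre is formed. The step needs site selectivity, which is secured because the other ortho position carries a methoxy group and because directed palladation reaches a C–H bond meta to both methoxy groups that electrophilic substitution would not attack; K2HPO4 traps the HBr, which spares the silyl ether, and is too mild to promote protodecarboxylation of the electron-rich acid.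

Step 6
Reactants: 9 5,7-dimethoxy-6-[(triisopropylsilyloxy)methyl]phthalide
Product: 11 racemic 3-hydroxy-5,7-dimethoxy-6-[(triisopropylsilyloxy)methyl]phthalide, via potassium C3 carbanion 10 (not isolated)
Conditions: KN(SiMe3)2 (1.1 equiv), THF, −78 °C; then 2-(phenylsulfonyl)-3-phenyloxaziridine (1.3 equiv), −78 °C; aq. NH4Cl
Reagents that add atoms: 2-(phenylsulfonyl)-3-phenyloxaziridine (Davis oxaziridine), O=S(=O)(c1ccccc1)N1OC1c1ccccc1
Why: Proposed new method: the C3–H bonds of 9 are benzylic, bear the lactone oxygen and are conjugated through the ring with the C1 carbonyl, so KN(SiMe3)2 should give the C3 carbanion (an extended enolate of the kind used for C3 alkylation and aldol reactions of phthalides), and an N-sulfonyloxaziridine should transfer an oxygen atom to it to give the hemiacetal directly as a racemate; the closest known reaction type is the Davis hydroxylation of ester and lactone enolates, and C3 is the only acidic C–H in 9.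

Step 7
Reactants: 11 racemic 3-hydroxy-5,7-dimethoxy-6-[(triisopropylsilyloxy)methyl]phthalide
Product: 12 racemic 3,7-dihydroxy-5-methoxy-6-[(triisopropylsilyloxy)methyl]phthalide
Conditions: BCl3 (2.2 equiv, 1 M in CH2Cl2), CH2Cl2, −78 °C to −10 °C; H2O quench at 0 °C
Reagents that add atoms: none
Why: Chelation-controlled ether cleavage, known for 5,7-dimethoxyphthalides: BCl3 is held between the C1 carbonyl oxygen and the peri C7 methoxy oxygen and chloride removes only that methyl group, while the C5 ether has no such chelate and the hemiacetal hydroxyl returns on aqueous work-up.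

Step 8
Reactants: 12 racemic 3,7-dihydroxy-5-methoxy-6-[(triisopropylsilyloxy)methyl]phthalide
Product: 13 (3R)-3-acetoxy-7-hydroxy-5-methoxy-6-[(triisopropylsilyloxy)methyl]phthalide
Conditions: immobilised Burkholderia cepacia lipase, vinyl acetate, Et3N (5 mol %), toluene, 40 °C
Reagents that add atoms: vinyl acetate, CC(=O)OC=C
Why: Lipase-catalysed dynamic kinetic resolution by irreversible transesterification, precedented for cyclic acyl hemiacetals (5-hydroxybutenolides): the enzyme should acetylate the (R)-hemiacetal while the (S)-hemiacetal racemises through the open formyl acid, so C3 is fixed as (R); the hydrogen-bonded C7 phenol is not acetylated and the silyl ether keeps the primary alcohol out of the reaction.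

Step 9
Reactants: 13 (3R)-3-acetoxy-7-hydroxy-5-methoxy-6-[(triisopropylsilyloxy)methyl]phthalide
Product: 14 (3R)-3-acetoxy-7-hydroxy-6-(hydroxymethyl)-5-methoxyphthalide
Conditions: HF·pyridine, pyridine, THF, 0 °C to 25 °C
Reagents that add atoms: none
Why: Fluoride-driven cleavage of the Si–O bond of a primary TIPS ether under buffered, non-basic conditions should leave the acetate acylal, the lactone and the C3 configuration untouched.

Step 10
Reactants: 15 methyl 2,4-dihydroxy-3,6-dimethylbenzoate
Product: 16 methyl 2-hydroxy-4-methoxy-3,6-dimethylbenzoate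
Conditions: MeI (1.1 equiv), K2CO3, acetone, reflux
Reagents that add atoms: iodomethane, CI
Why: Williamson O-methylation with one equivalent of MeI takes the free C4 phenol, because the C2 phenol is hydrogen-bonded to the ester carbonyl.

Step 11
Reactants: 16 methyl 2-hydroxy-4-methoxy-3,6-dimethylbenzoate
Product: 17 2-hydroxy-4-methoxy-3,6-dimethylbenzoic acid (rhizonic acid)
Conditions: KOH, DMSO/H2O, 80 °C; then cold 1 M HCl
Reagents that add atoms: potassium hydroxide, [K+].[OH-]
Why: Saponification of a hindered methyl ester is helped by aqueous DMSO, and cold acidification should avoid decarboxylation of the electron-rich salicylic acid.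

Step 12
Reactants: 14 (3R)-3-acetoxy-7-hydroxy-6-(hydroxymethyl)-5-methoxyphthalide; 17 2-hydroxy-4-methoxy-3,6-dimethylbenzoic acid
Product: 18 [(3R)-3-acetoxy-7-hydroxy-5-methoxy-1-oxo-1,3-dihydroisobenzofuran-6-yl]methyl 2-hydroxy-4-methoxy-3,6-dimethylbenzoate
Conditions: PPh3, DIAD, THF, 0 °C to 25 °C
Reagents that add atoms: none
Why: Mitsunobu esterification activates the primary benzylic alcohol instead of the hindered acid, and the carboxylate, far more acidic than either chelated phenol, displaces the oxyphosphonium group at CH2 without involving C3.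

Step 13
Reactants: 18 [(3R)-3-acetoxy-7-hydroxy-5-methoxy-1-oxo-1,3-dihydroisobenzofuran-6-yl]methyl 2-hydroxy-4-methoxy-3,6-dimethylbenzoate
Product: 19 [(3R)-3,7-dihydroxy-5-methoxy-1-oxo-1,3-dihydroisobenzofuran-6-yl]methyl 2-hydroxy-4-methoxy-3,6-dimethylbenzoate
Conditions: immobilised Burkholderia cepacia lipase, n-BuOH, MTBE, 25 °C; filtration and evaporation below 25 °C
Reagents that add atoms: none
Why: Lipase-catalysed alcoholysis with n-butanol, known for acyloxybutenolides, cleaves the acyl–oxygen bond of the (R)-acetate (the enantiomer the enzyme made), so the C3–O bond and the (R) configuration are kept under neutral conditions; the hindered benzylic rhizonate should not be a lipase substrate.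

**Compound list**
1 | 2,6-dimethoxybenzoic acid | COc1cccc(OC)c1C(=O)O | starting material
2 | 2,6-dimethoxybenzyl alcohol | COc1cccc(OC)c1CO | intermediate
3 | [(2,6-dimethoxybenzyl)oxy]triisopropylsilane | COc1cccc(OC)c1CO[Si](C(C)C)(C(C)C)C(C)C | intermediate
4 | [(3-bromo-2,6-dimethoxybenzyl)oxy]triisopropylsilane | COc1ccc(Br)c(OC)c1CO[Si](C(C)C)(C(C)C)C(C)C | intermediate
5 | 2,4-dimethoxy-3-[(triisopropylsilyloxy)methyl]phenyllithium (formed and used in the flask) | COc1ccc([Li])c(OC)c1CO[Si](C(C)C)(C(C)C)C(C)C | intermediate
6 | 2,4-dimethoxy-3-[(triisopropylsilyloxy)methyl]benzoic acid | COc1ccc(C(=O)O)c(OC)c1CO[Si](C(C)C)(C(C)C)C(C)C | intermediate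
7 | dibromomethane | BrCBr | starting material
8 | potassium 6-(bromomethyl)-2,4-dimethoxy-3-[(triisopropylsilyloxy)methyl]benzoate (formed and used in the flask) | COc1cc(CBr)c(C(=O)[O-])c(OC)c1CO[Si](C(C)C)(C(C)C)C(C)C.[K+] | intermediate
9 | 5,7-dimethoxy-6-[(triisopropylsilyloxy)methyl]phthalide | COc1cc2c(c(OC)c1CO[Si](C(C)C)(C(C)C)C(C)C)C(=O)OC2 | intermediate
10 | potassium C3 carbanion of 9 (formed and used in the flask) | COc1cc2[CH-]OC(=O)c2c(OC)c1CO[Si](C(C)C)(C(C)C)C(C)C.[K+] | intermediate
11 | racemic 3-hydroxy-5,7-dimethoxy-6-[(triisopropylsilyloxy)methyl]phthalide | COc1cc2c(c(OC)c1CO[Si](C(C)C)(C(C)C)C(C)C)C(=O)OC2O | intermediate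
12 | racemic 3,7-dihydroxy-5-methoxy-6-[(triisopropylsilyloxy)methyl]phthalide | COc1cc2c(c(O)c1CO[Si](C(C)C)(C(C)C)C(C)C)C(=O)OC2O | intermediate
13 | (3R)-3-acetoxy-7-hydroxy-5-methoxy-6-[(triisopropylsilyloxy)methyl]phthalide | COc1cc2c(c(O)c1CO[Si](C(C)C)(C(C)C)C(C)C)C(=O)O[C@H]2OC(C)=O | intermediate
14 | (3R)-3-acetoxy-7-hydroxy-6-(hydroxymethyl)-5-methoxyphthalide | COc1cc2c(c(O)c1CO)C(=O)O[C@H]2OC(C)=O | intermediate
15 | methyl 2,4-dihydroxy-3,6-dimethylbenzoate | COC(=O)c1c(C)cc(O)c(C)c1O | starting material
16 | methyl 2-hydroxy-4-methoxy-3,6-dimethylbenzoate | COC(=O)c1c(C)cc(OC)c(C)c1O | intermediate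
17 | 2-hydroxy-4-methoxy-3,6-dimethylbenzoic acid (rhizonic acid) | COc1cc(C)c(C(=O)O)c(O)c1C | intermediate
18 | [(3R)-3-acetoxy-7-hydroxy-5-methoxy-1-oxo-1,3-dihydroisobenzofuran-6-yl]methyl 2-hydroxy-4-methoxy-3,6-dimethylbenzoate | COc1cc(C)c(C(=O)OCc2c(OC)cc3c(c2O)C(=O)O[C@H]3OC(C)=O)c(O)c1C | intermediate
19 | [(3R)-3,7-dihydroxy-5-methoxy-1-oxo-1,3-dihydroisobenzofuran-6-yl]methyl 2-hydroxy-4-methoxy-3,6-dimethylbenzoate | COc1cc(C)c(C(=O)OCc2c(OC)cc3c(c2O)C(=O)O[C@H]3O)c(O)c1C | target

**Step count**
Total: 13 steps. Longest linear sequence: 11 steps (steps 1 to 9, 12 and 13); steps 10 and 11 form the side branch to rhizonic acid.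

**Steps most likely to fail**

Step 6 (proposed method). Deprotonation may stay incomplete, so that the carbanion adds to the lactone carbonyl of unreacted 9 or to the ring-opened aldehyde form of the product, and C3 may be oxidised twice. The fallback uses known reactions, sets out from 9 and comes back at 11. The lactone is opened with KOH in aqueous MeOH and the potassium carboxylate is alkylated with MeI in DMF to give methyl 6-(hydroxymethyl)-2,4-dimethoxy-3-[(triisopropylsilyloxy)methyl]benzoate F1. MnO2 in CH2Cl2 oxidises the benzylic alcohol to methyl 6-formyl-2,4-dimethoxy-3-[(triisopropylsilyloxy)methyl]benzoate F2. LiOH in aqueous THF, helped by the neighbouring aldehyde, cleaves the ester, and mild acidification closes the hemiacetal 11.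

Step 7. The silyl ether may be lost, or the electron-rich benzylic C–O bond may ionise under the Lewis acid, helped by HCl released when the hemiacetal meets BCl3. The fallback sets out from 11 and comes back at 18 by giving up the silyl ether on purpose. Excess BCl3 at 25 °C should demethylate C7 and turn the benzylic silyl ether into the chloride, racemic 6-(chloromethyl)-3,7-dihydroxy-5-methoxyphthalide F3. The lipase acetylation of step 8 should then give (3R)-3-acetoxy-6-(chloromethyl)-7-hydroxy-5-methoxyphthalide F4. The potassium salt of 17 (KHCO3, DMF, 25 °C) is alkylated by this chloride to give 18, which replaces the desilylation and the Mitsunobu step by a carboxylate alkylation.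

Step 8. Acyl transfer may be poorly enantioselective or favour the (S)-hemiacetal, or the slow-reacting hemiacetal may racemise too slowly for the resolution to become dynamic. The fallback sets out from 12 and comes back at 13. It is an acylative dynamic kinetic resolution with a small-molecule chiral acyl-transfer catalyst (benzotetramisole, an isothiourea available as either enantiomer), acetic anhydride and i-Pr2NEt in toluene at low temperature. The catalyst enantiomer is chosen for the (R)-acetate, and no new compound is made.

**Further compounds**
F1 | step 6 | methyl 6-(hydroxymethyl)-2,4-dimethoxy-3-[(triisopropylsilyloxy)methyl]benzoate | COC(=O)c1c(CO)cc(OC)c(CO[Si](C(C)C)(C(C)C)C(C)C)c1OC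
F2 | step 6 | methyl 6-formyl-2,4-dimethoxy-3-[(triisopropylsilyloxy)methyl]benzoate | COC(=O)c1c(C=O)cc(OC)c(CO[Si](C(C)C)(C(C)C)C(C)C)c1OC
F3 | step 7 | racemic 6-(chloromethyl)-3,7-dihydroxy-5-methoxyphthalide | COc1cc2c(c(O)c1CCl)C(=O)OC2O
F4 | step 7 | (3R)-3-acetoxy-6-(chloromethyl)-7-hydroxy-5-methoxyphthalide | COc1cc2c(c(O)c1CCl)C(=O)O[C@H]2OC(C)=O
F0 | step 8 | none | none
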